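**Retrosynthetic overview**
1. Shimalactone B (34) ⇐ (E,Z,Z,E)-tetraene 32 by thermal 8π-conrotatory/6π-disrotatory electrocyclisation (cyclobutane and cyclohexadiene formed last); 32 ⇐ Stille coupling of east trienyl iodide 19 and west dienylstannane 31.
2. 19 ⇐ bridge aldehyde 16 by two Wittig homologations and a Stork–Zhao iodo-olefination.
3. Oxabicyclo[2.2.1]heptane 14 ⇐ lactol acetate 12: γ-lactone ring first (step 6), then the cyclopentanone ring by intramolecular Mukaiyama aldol of the ethyl-ketone enol silane onto the masked aldehyde (step 7).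
4. 12 ⇐ lactone 4: C7 quaternary centre by Pd-catalysed asymmetric allylic alkylation of isoprene monoepoxide, C4 quaternary centre by lactone-enolate methylation, ethyl ketone by EtLi opening of the lactone.
5. 31 ⇐ (Z)-iodo-dienal 26 + but-2-yne by catalytic asymmetric alkenylzinc addition; 26 from propargyl alcohol.

Assumption: the sense of induction of the chiral ligands in steps 1 and 18 is assigned by analogy with closely related reactions; if either proves opposite, the antipodal ligand is used.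

**East fragment**

Step 1
Reactants: 1 2-ethenyl-2-methyloxirane (racemic); 2 tert-butyl methyl propanedioate
Product: 4 tert-butyl (4R)-4-ethenyl-4-methyl-2-oxooxolane-3-carboxylate (C3 epimers), via hydroxy malonate 3 (not isolated)
Conditions: [Pd2(dba)3]·CHCl3 (1 mol %), (R,R)-Trost ligand (3 mol %), CH2Cl2, rt; then DBU (0.2 equiv), rt
Reagents that add atoms: none
Why: Tsuji–Trost asymmetric allylic alkylation run as a dynamic kinetic asymmetric transformation of the racemic vinyl epoxide, in which the alkoxide of the π-allyl zwitterion deprotonates the malonate and delivers it to the tertiary terminus while the chiral ligand sets the quaternary C4 (R), after which the primary alcohol lactonises on the methyl ester in preference to the tert-butyl ester (C3 stays enolisable and is set later).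

Step 2
Reactants: 4 vinyl lactone
Product: 6 tert-butyl (4R)-4-(dimethoxymethyl)-4-methyl-2-oxooxolane-3-carboxylate (C3 epimers), via aldehyde 5 (not isolated)
Conditions: O3, CH2Cl2/MeOH (4:1), −78 °C; Me2S; then TsOH·H2O (0.1 equiv), rt
Reagents that add atoms: methanol, CO
Why: Ozonolysis cleaves the only C=C bond and the neopentyl aldehyde is acetalised in the same pot, which protects it and makes it the larger of the two groups on the untouched quaternary C4.

Step 3
Reactants: 6 acetal lactone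
Product: 7 tert-butyl (3S,4R)-4-(dimethoxymethyl)-3,4-dimethyl-2-oxooxolane-3-carboxylate
Conditions: NaH, THF, 0 °C; MeI, −30 → 0 °C
Reagents that add atoms: iodomethane, CI
Why: Alkylation of the malonate-type lactone enolate takes place on the face anti to the branched dimethoxymethyl group, that is syn to the C4 methyl, which sets the second quaternary centre as the cis-dimethyl (3S,4R) isomer (expected about 6:1, minor isomer removed by chromatography).

Step 4
Reactants: 7 dimethyl lactone
Product: 9 tert-butyl (2S)-2-[(2R)-1-hydroxy-3,3-dimethoxy-2-methylpropan-2-yl]-2-methyl-3-oxopentanoate (in equilibrium with its cyclic hemiketal), via lithium lactolate 8 (not isolated)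
Conditions: EtLi (1.2 equiv), THF, −78 °C; AcOH, −78 °C → rt
Reagents that add atoms: ethyllithium, [Li]CC
Why: Mono-addition of an organolithium to the lactone stops at the lithium lactolate at −78 °C while the tert-butyl ester and the acetal are inert, and the liberated neopentyl alcohol cannot relactonise onto a tert-butyl ester, so the ethyl ketone is unmasked with no stereocentre affected.

Step 5
Reactants: 9 hydroxy ketone
Product: 10 tert-butyl (2S)-2-[(2R)-1-{[tert-butyl(diphenyl)silyl]oxy}-3,3-dimethoxy-2-methylpropan-2-yl]-2-methyl-3-oxopentanoate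
Conditions: TBDPSCl, imidazole, DMAP (cat.), DMF, 40 °C
Reagents that add atoms: tert-butyl(chloro)diphenylsilane, CC(C)(C)[Si](Cl)(c1ccccc1)c1ccccc1
Why: Silylation of the primary alcohol drains the hemiketal equilibrium through the open form and installs an acid-tolerant protecting group for the next step.

Step 6
Reactants: 10 silyl ether
Product: 12 (3R,4S)-3-{[tert-butyl(diphenyl)silyl]oxymethyl}-3,4-dimethyl-5-oxo-4-propanoyloxolan-2-yl acetate (C2 anomers), via pseudo-acid 11 (not isolated)
Conditions: TFA/H2O/CH2Cl2 (5:1:10), 0 °C → rt; evaporate; Ac2O, pyridine, DMAP (cat.), CH2Cl2, 0 °C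
Reagents that add atoms: water, O; acetic anhydride, CC(=O)OC(C)=O
Why: Acidolysis removes the tert-butyl ester and hydrolyses the acetal, the γ-aldehydo acid closes spontaneously to the five-membered pseudo-acid (which also shields the β-keto acid from decarboxylation), and acetylation turns the lactol into an acyloxocarbenium precursor, the anomeric centre being inconsequential.

Step 7
Reactants: 12 lactol acetate
Product: 14 (1S,4S,6R,7R)-7-{[tert-butyl(diphenyl)silyl]oxymethyl}-4,6,7-trimethyl-2-oxabicyclo[2.2.1]heptane-3,5-dione, via silyl enol ether 13 (not isolated)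
Conditions: Me3SiOTf (1.3 equiv), Et3N (1.5 equiv), CH2Cl2, 0 °C; BF3·OEt2 (2 equiv), −78 → −20 °C; then DBU (0.1 equiv), CH2Cl2, rt
Reagents that add atoms: none
Why: Intramolecular Mukaiyama aldol reaction in which the enol silane of the ethyl ketone (enolisable on one side only) adds to the acyloxocarbenium ion released from the lactol acetate, closing the cyclopentanone ring across the lactone so that the C1 bridgehead configuration is dictated by the ring fusion, while the epimerisable C6 methyl is equilibrated by DBU to the endo position away from the syn C7 substituent.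

Step 8
Reactants: 14 silyl ether
Product: 15 (1S,4S,6R,7R)-7-(hydroxymethyl)-4,6,7-trimethyl-2-oxabicyclo[2.2.1]heptane-3,5-dione
Conditions: Bu4NF, AcOH (1:1), THF, 0 °C → rt
Reagents that add atoms: none
Why: Buffered fluoride desilylation frees the neopentyl alcohol without opening the strained β-keto lactone, and the alcohol (anti to the lactone bridge) cannot translactonise.

Step 9
Reactants: 15 alcohol
Product: 16 (1S,4S,6R,7S)-4,6,7-trimethyl-3,5-dioxo-2-oxabicyclo[2.2.1]heptane-7-carbaldehyde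
Conditions: Dess–Martin periodinane, CH2Cl2, rt
Reagents that add atoms: none
Why: Dess–Martin oxidation gives the non-enolisable aldehyde under neutral conditions that leave the ketone, the lactone and the C6 centre untouched.

Step 10
Reactants: 16 aldehyde
Product: 17 (2E)-2-methyl-3-[(1S,4S,6R,7S)-4,6,7-trimethyl-3,5-dioxo-2-oxabicyclo[2.2.1]heptan-7-yl]prop-2-enal
Conditions: Ph3P=C(Me)CHO (1.5 equiv), PhMe, 100 °C
Reagents that add atoms: 2-(triphenylphosphoranylidene)propanal, CC(C=O)=P(c1ccccc1)(c1ccccc1)c1ccccc1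
Why: Wittig olefination with a stabilised formyl ylide reacts only at the aldehyde (the hindered ketone and the lactone are inert), gives the (E)-trisubstituted enal and needs no redox step that the ketone would not survive.

Step 11
Reactants: 17 enal
Product: 18 (2E,4E)-2,4-dimethyl-5-[(1S,4S,6R,7S)-4,6,7-trimethyl-3,5-dioxo-2-oxabicyclo[2.2.1]heptan-7-yl]penta-2,4-dienal
Conditions: Ph3P=C(Me)CHO (1.3 equiv), PhMe, 90 °C
Reagents that add atoms: 2-(triphenylphosphoranylidene)propanal, CC(C=O)=P(c1ccccc1)(c1ccccc1)c1ccccc1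
Why: A second stabilised-ylide Wittig homologation gives the (E,E)-dienal, and the doubly conjugated product is too unreactive to homologate further under these conditions.

Step 12
Reactants: 18 dienal
Product: 19 (1S,4S,6R,7S)-7-[(1E,3E,5Z)-6-iodo-2,4-dimethylhepta-1,3,5-trien-1-yl]-4,6,7-trimethyl-2-oxabicyclo[2.2.1]heptane-3,5-dione
Conditions: [Ph3PEt]I, n-BuLi, THF, rt; I2, −78 °C; NaN(SiMe3)2, −78 °C; then 18, −78 → −20 °C
Reagents that add atoms: ethyltriphenylphosphonium iodide, CC[P+](c1ccccc1)(c1ccccc1)c1ccccc1.[I-]; iodine, II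
Why: Stork–Zhao Wittig olefination with the non-stabilised α-iodo ylide gives the (Z)-2-iodoalkene (iodine cis to the chain) under kinetic control at low temperature, where only the aldehyde reacts.

**West fragment**

Step 13
Reactants: 20 prop-2-yn-1-ol
Product: 22 (2Z)-3-iodo-2-methylprop-2-en-1-ol, via alkenylmagnesium alkoxide 21 (not isolated)
Conditions: MeMgBr (3 equiv), copper monoiodide (10 mol %), THF, −10 °C → rt; I2, −78 → 0 °C; aq NH4Cl
Reagents that add atoms: methylmagnesium bromide, C[Mg]Br; iodine, II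
Why: Copper-catalysed anti-carbomagnesiation of the propargylic alkoxide places the methyl on C2 and magnesium on C3 in a five-membered chelate, so iodinolysis with retention gives the (Z)-iodide (iodine cis to CH2OH).

Step 14
Reactants: 22 iodo alcohol
Product: 23 (2Z)-3-iodo-2-methylprop-2-enal
Conditions: MnO2, CH2Cl2, rt, dark; used at once
Reagents that add atoms: none
Why: Allylic oxidation with MnO2 is neutral and mild enough to keep the (Z)-geometry of the sensitive enal.

Step 15
Reactants: 23 enal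
Product: 24 ethyl (2E,4Z)-5-iodo-2,4-dimethylpenta-2,4-dienoate
Conditions: Ph3P=C(Me)CO2Et, CH2Cl2, rt
Reagents that add atoms: ethyl 2-(triphenylphosphoranylidene)propanoate, CCOC(=O)C(C)=P(c1ccccc1)(c1ccccc1)c1ccccc1
Why: Wittig olefination with a stabilised ylide gives the (E)-trisubstituted enoate at room temperature while the (Z)-iodoalkene is retained.

Step 16
Reactants: 24 dienoate
Product: 25 (2E,4Z)-5-iodo-2,4-dimethylpenta-2,4-dien-1-ol
Conditions: i-Bu2AlH (2.2 equiv), CH2Cl2, −78 °C; aqueous work-up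
Reagents that add atoms: none
Why: 1,2-Reduction of the conjugated ester by the aluminium hydride gives the allylic alcohol without touching the vinyl iodide or the alkene geometry.

Step 17
Reactants: 25 dienol
Product: 26 (2E,4Z)-5-iodo-2,4-dimethylpenta-2,4-dienal
Conditions: MnO2, CH2Cl2, rt
Reagents that add atoms: none
Why: Allylic oxidation with MnO2 gives the dienal without isomerisation of either double bond.

Step 18
Reactants: 26 dienal; 27 but-2-yne
Product: 30 (2E,4R,5E,7Z)-8-iodo-3,5,7-trimethylocta-2,5,7-trien-4-ol, via alkenylborane 28 (not isolated), via alkenylzinc 29 (not isolated)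
Conditions: Cy2BH, PhMe, 0 °C → rt; Me2Zn, −78 °C; (+)-MIB (5 mol %); then 26, −20 → 0 °C; aq NH4Cl
Reagents that add atoms: none
Why: Syn-hydroboration of the alkyne fixes the (E)-2-methylbut-2-enyl geometry, boron-to-zinc transmetalation gives the alkenylzinc, and the amino-alcohol-catalysed asymmetric addition (Oppolzer type) to the α-branched enal sets the (R)-carbinol under ligand control while the vinyl iodide is inert.

Step 19
Reactants: 30 iodide
Product: 31 (2E,4R,5E,7Z)-3,5,7-trimethyl-8-(trimethylstannyl)octa-2,5,7-trien-4-ol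
Conditions: (Me3Sn)2 (1.5 equiv), Pd(PPh3)4 (5 mol %), PhMe, 60 °C
Reagents that add atoms: hexamethylditin, C[Sn](C)(C)[Sn](C)(C)C
Why: Palladium-catalysed stannylation of the vinyl iodide proceeds with retention of the (Z)-geometry and tolerates the free bis-allylic alcohol.

**Union**

Step 20
Reactants: 19 trienyl iodide; 31 dienylstannane
Product: 34 shimalactone B, via tetraene 32 (not isolated), via cyclooctatriene 33 (not isolated)
Conditions: Pd(PPh3)4 (10 mol %), copper thiophene-2-carboxylate Cu(O2CC4H3S) (1.5 equiv), DMF, rt, dark; then rt → 40 °C; HPLC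
Reagents that add atoms: none
Why: Stille coupling with retention at both (Z)-alkenes gives the (E,Z,Z,E)-tetraene, which undergoes thermal 8π-conrotatory closure (C7 and C8 arms trans) and 6π-disrotatory closure (cis ring fusion) to fix the relative configuration of the four new centres, while the sense of conrotation is biased only by the adjacent carbinol, so 34 is separated from its bicyclooctadiene diastereomer by HPLC.

**Compound list**

1 | 2-ethenyl-2-methyloxirane (isoprene monoepoxide, racemic) | CC1(C=C)CO1 | starting material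
2 | tert-butyl methyl propanedioate | COC(=O)CC(=O)OC(C)(C)C | starting material
3 | 1-tert-butyl 3-methyl 2-[(2R)-1-hydroxy-2-methylbut-3-en-2-yl]propanedioate (C2 epimers) | OC[C@](C)(C=C)C(C(=O)OC)C(=O)OC(C)(C)C | intermediate
4 | tert-butyl (4R)-4-ethenyl-4-methyl-2-oxooxolane-3-carboxylate (C3 epimers) | O=C1OC[C@](C)(C=C)C1C(=O)OC(C)(C)C | intermediate
5 | tert-butyl (4R)-4-formyl-4-methyl-2-oxooxolane-3-carboxylate (C3 epimers) | O=C1OC[C@](C)(C=O)C1C(=O)OC(C)(C)C | intermediate
6 | tert-butyl (4R)-4-(dimethoxymethyl)-4-methyl-2-oxooxolane-3-carboxylate (C3 epimers) | O=C1OC[C@](C)(C(OC)OC)C1C(=O)OC(C)(C)C | intermediate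
7 | tert-butyl (3S,4R)-4-(dimethoxymethyl)-3,4-dimethyl-2-oxooxolane-3-carboxylate | O=C1OC[C@](C)(C(OC)OC)[C@]1(C)C(=O)OC(C)(C)C | intermediate
8 | lithium (3S,4R)-3-(tert-butoxycarbonyl)-4-(dimethoxymethyl)-2-ethyl-3,4-dimethyloxolan-2-olate (C2 epimers) | [Li+].[O-]C1(CC)OC[C@](C)(C(OC)OC)[C@]1(C)C(=O)OC(C)(C)C | intermediate
9 | tert-butyl (2S)-2-[(2R)-1-hydroxy-3,3-dimethoxy-2-methylpropan-2-yl]-2-methyl-3-oxopentanoate | CCC(=O)[C@@](C)(C(=O)OC(C)(C)C)[C@](C)(CO)C(OC)OC | intermediate
10 | tert-butyl (2S)-2-[(2R)-1-{[tert-butyl(diphenyl)silyl]oxy}-3,3-dimethoxy-2-methylpropan-2-yl]-2-methyl-3-oxopentanoate | CCC(=O)[C@@](C)(C(=O)OC(C)(C)C)[C@](C)(CO[Si](c1ccccc1)(c1ccccc1)C(C)(C)C)C(OC)OC | intermediate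
11 | (3S,4R)-4-{[tert-butyl(diphenyl)silyl]oxymethyl}-5-hydroxy-3,4-dimethyl-3-propanoyloxolan-2-one (C5 anomers) | OC1OC(=O)[C@](C)(C(=O)CC)[C@]1(C)CO[Si](c1ccccc1)(c1ccccc1)C(C)(C)C | intermediate
12 | (3R,4S)-3-{[tert-butyl(diphenyl)silyl]oxymethyl}-3,4-dimethyl-5-oxo-4-propanoyloxolan-2-yl acetate (C2 anomers) | CC(=O)OC1OC(=O)[C@](C)(C(=O)CC)[C@]1(C)CO[Si](c1ccccc1)(c1ccccc1)C(C)(C)C | intermediate
13 | (3R,4S)-3-{[tert-butyl(diphenyl)silyl]oxymethyl}-3,4-dimethyl-5-oxo-4-[(1Z)-1-(trimethylsilyloxy)prop-1-en-1-yl]oxolan-2-yl acetate | CC(=O)OC1OC(=O)[C@](C)(/C(O[Si](C)(C)C)=C/C)[C@]1(C)CO[Si](c1ccccc1)(c1ccccc1)C(C)(C)C | intermediate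
14 | (1S,4S,6R,7R)-7-{[tert-butyl(diphenyl)silyl]oxymethyl}-4,6,7-trimethyl-2-oxabicyclo[2.2.1]heptane-3,5-dione | CC(C)(C)[Si](c1ccccc1)(c1ccccc1)OC[C@]1(C)[C@H]2OC(=O)[C@]1(C)C(=O)[C@@H]2C | intermediate
15 | (1S,4S,6R,7R)-7-(hydroxymethyl)-4,6,7-trimethyl-2-oxabicyclo[2.2.1]heptane-3,5-dione | OC[C@]1(C)[C@H]2OC(=O)[C@]1(C)C(=O)[C@@H]2C | intermediate
16 | (1S,4S,6R,7S)-4,6,7-trimethyl-3,5-dioxo-2-oxabicyclo[2.2.1]heptane-7-carbaldehyde | O=C[C@]1(C)[C@H]2OC(=O)[C@]1(C)C(=O)[C@@H]2C | intermediate
17 | (2E)-2-methyl-3-[(1S,4S,6R,7S)-4,6,7-trimethyl-3,5-dioxo-2-oxabicyclo[2.2.1]heptan-7-yl]prop-2-enal | O=C/C(C)=C/[C@]1(C)[C@H]2OC(=O)[C@]1(C)C(=O)[C@@H]2C | intermediate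
18 | (2E,4E)-2,4-dimethyl-5-[(1S,4S,6R,7S)-4,6,7-trimethyl-3,5-dioxo-2-oxabicyclo[2.2.1]heptan-7-yl]penta-2,4-dienal | O=C/C(C)=C/C(C)=C/[C@]1(C)[C@H]2OC(=O)[C@]1(C)C(=O)[C@@H]2C | intermediate
19 | (1S,4S,6R,7S)-7-[(1E,3E,5Z)-6-iodo-2,4-dimethylhepta-1,3,5-trien-1-yl]-4,6,7-trimethyl-2-oxabicyclo[2.2.1]heptane-3,5-dione | C/C(I)=C/C(C)=C/C(C)=C/[C@]1(C)[C@H]2OC(=O)[C@]1(C)C(=O)[C@@H]2C | intermediate
20 | prop-2-yn-1-ol | C#CCO | starting material
21 | bromomagnesium (2Z)-3-(bromomagnesio)-2-methylprop-2-en-1-olate | Br[Mg]OC/C(C)=C\[Mg]Br | intermediate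
22 | (2Z)-3-iodo-2-methylprop-2-en-1-ol | OC/C(C)=C\I | intermediate
23 | (2Z)-3-iodo-2-methylprop-2-enal | O=C/C(C)=C\I | intermediate
24 | ethyl (2E,4Z)-5-iodo-2,4-dimethylpenta-2,4-dienoate | CCOC(=O)/C(C)=C/C(C)=C\I | intermediate
25 | (2E,4Z)-5-iodo-2,4-dimethylpenta-2,4-dien-1-ol | OC/C(C)=C/C(C)=C\I | intermediate
26 | (2E,4Z)-5-iodo-2,4-dimethylpenta-2,4-dienal | O=C/C(C)=C/C(C)=C\I | intermediate
27 | but-2-yne | CC#CC | starting material
28 | [(2Z)-but-2-en-2-yl]dicyclohexylborane | C/C=C(\C)B(C1CCCCC1)C1CCCCC1 | intermediate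
29 | [(2E)-but-2-en-2-yl](methyl)zinc | C/C=C(\C)[Zn]C | intermediate
30 | (2E,4R,5E,7Z)-8-iodo-3,5,7-trimethylocta-2,5,7-trien-4-ol | C/C=C(\C)[C@@H](O)/C(C)=C/C(C)=C\I | intermediate
31 | (2E,4R,5E,7Z)-3,5,7-trimethyl-8-(trimethylstannyl)octa-2,5,7-trien-4-ol | C/C=C(\C)[C@@H](O)/C(C)=C/C(C)=C\[Sn](C)(C)C | intermediate
32 | (1S,4S,6R,7S)-7-[(1E,3E,5Z,7Z,9E,11R,12E)-11-hydroxy-2,4,6,8,10,12-hexamethyltetradeca-1,3,5,7,9,12-hexaen-1-yl]-4,6,7-trimethyl-2-oxabicyclo[2.2.1]heptane-3,5-dione | C/C=C(\C)[C@@H](O)/C(C)=C/C(C)=C\C(C)=C/C(C)=C/C(C)=C/[C@]1(C)[C@H]2OC(=O)[C@]1(C)C(=O)[C@@H]2C | intermediate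
33 | all-cis 1,3,5,7-tetramethylcycloocta-1,3,5-triene carrying at C7 the (R)-hydroxy[(E)-but-2-en-2-yl]methyl group and at C8 the (E)-2-(oxabicycloheptanedionyl)-1-methylethenyl arm, the two arms trans | C/C=C(\C)[C@@H](O)[C@@]1(C)/C=C(C)\C=C(C)/C=C(C)\[C@@H]1/C(C)=C/[C@]1(C)[C@H]2OC(=O)[C@]1(C)C(=O)[C@@H]2C | intermediate
34 | shimalactone B | C/C=C(\C)[C@@H](O)[C@@]1(C)[C@@H]2C(C)=CC(C)=C[C@]2(C)[C@@H]1/C(C)=C/[C@]1(C)[C@H]2OC(=O)[C@]1(C)C(=O)[C@@H]2C | target

**Totals**
Total step count: 20. Longest linear sequence: 13 steps (steps 1–12, then step 20); the west branch is steps 13–19 (7 steps) and joins at step 20.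

**Three steps most likely to fail**

Step 20. The coupling and cascade are reliable, but both senses of conrotation are open and 34 may be the minor diastereomer. The fallback sets out from 31 and comes back at 34. Compound 31 is silylated (Et3SiCl, imidazole, CH2Cl2) to triethyl{[(2E,4R,5E,7Z)-3,5,7-trimethyl-8-(trimethylstannyl)octa-2,5,7-trien-4-yl]oxy}silane F3. Coupling with 19 under the step 20 conditions gives the O-triethylsilyl tetraene F4, which closes through the O-triethylsilyl cyclooctatriene F5 to shimalactone B triethylsilyl ether F6. The bulky silyloxy group next to the forming bond changes the preferred rotamer of the carbinol and so shifts the sense of conrotation. HF·pyridine (THF, 0 °C) then gives 34.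

Step 7. Closing a bridged ring by attack of an enol silane on a ring oxocarbenium ion is geometrically demanding. The fallback sets out from 11 and comes back at 14. The pseudo-acid is opened with Me3SiCHN2 (MeOH/PhMe, 0 °C) to methyl (2S)-2-[(2R)-1-{[tert-butyl(diphenyl)silyl]oxy}-2-methyl-3-oxopropan-2-yl]-2-methyl-3-oxopentanoate F1. Its ketone is deprotonated with LiN(SiMe3)2 (THF, −78 °C) for a classical intramolecular enolate aldol addition to the free aldehyde. This gives methyl (1S,2R,3S,4R)-2-{[tert-butyl(diphenyl)silyl]oxymethyl}-3-hydroxy-1,2,4-trimethyl-5-oxocyclopentane-1-carboxylate F2 (hydroxyl cis to the ester; the trans aldol returns by retro-aldol). F2 lactonises to 14 on warming, or with catalytic TsOH in PhMe with removal of methanol.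

Step 3. Facial selectivity rests only on the size difference between methyl and dimethoxymethyl on the neighbouring quaternary carbon. The fallback sets out from 6 and comes back at 7. The methylation is run under catalyst control instead: MeI, CsOH·H2O, toluene, −40 °C, with a C2-symmetric binaphthyl-derived spiro ammonium bromide as phase-transfer catalyst, using the antipode that reinforces attack syn to the C4 methyl. This fallback passes through no new compound (none F0).

**Further compounds**
F0 | step 3 | none | none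
F1 | step 7 | methyl (2S)-2-[(2R)-1-{[tert-butyl(diphenyl)silyl]oxy}-2-methyl-3-oxopropan-2-yl]-2-methyl-3-oxopentanoate | CCC(=O)[C@@](C)(C(=O)OC)[C@](C)(CO[Si](c1ccccc1)(c1ccccc1)C(C)(C)C)C=O
F2 | step 7 | methyl (1S,2R,3S,4R)-2-{[tert-butyl(diphenyl)silyl]oxymethyl}-3-hydroxy-1,2,4-trimethyl-5-oxocyclopentane-1-carboxylate | CC(C)(C)[Si](c1ccccc1)(c1ccccc1)OC[C@]1(C)[C@@H](O)[C@@H](C)C(=O)[C@@]1(C)C(=O)OC
F3 | step 20 | triethyl{[(2E,4R,5E,7Z)-3,5,7-trimethyl-8-(trimethylstannyl)octa-2,5,7-trien-4-yl]oxy}silane | C/C=C(\C)[C@@H](O[Si](CC)(CC)CC)/C(C)=C/C(C)=C\[Sn](C)(C)C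
F4 | step 20 | O-triethylsilyl tetraene (triethylsilyl ether of 32) | C/C=C(\C)[C@@H](O[Si](CC)(CC)CC)/C(C)=C/C(C)=C\C(C)=C/C(C)=C/C(C)=C/[C@]1(C)[C@H]2OC(=O)[C@]1(C)C(=O)[C@@H]2C
F5 | step 20 | O-triethylsilyl cyclooctatriene (triethylsilyl ether of 33) | C/C=C(\C)[C@@H](O[Si](CC)(CC)CC)[C@@]1(C)/C=C(C)\C=C(C)/C=C(C)\[C@@H]1/C(C)=C/[C@]1(C)[C@H]2OC(=O)[C@]1(C)C(=O)[C@@H]2C
F6 | step 20 | shimalactone B triethylsilyl ether | C/C=C(\C)[C@@H](O[Si](CC)(CC)CC)[C@@]1(C)[C@@H]2C(C)=CC(C)=C[C@]2(C)[C@@H]1/C(C)=C/[C@]1(C)[C@H]2OC(=O)[C@]1(C)C(=O)[C@@H]2C
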